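## Retrosynthetic overview

1. The oxirane is formed last: target 25 comes from titanium–tartrate epoxidation of the C15 allylic alcohol in macrocyclic diol 24, itself from double desilylation of 23.
2. The ten-membered ring is formed second: C1=C10 by ring-closing metathesis of 22, where ring strain enforces the Z alkene. The C8 ester comes from Mitsunobu inversion of carbinol 17 with acid 21.
3. Key C7–C8 bond: the β-carbon of a butenolide is made nucleophilic (allylchromium from bromide 13, a lactone homoenolate equivalent) and adds to the carbonyl carbon of 3-methylbut-3-enal 15. This sets C7 and C8 and unveils the α-methylene lactone.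
4. The lactone ring is formed first: 13 by ring-closing metathesis of the 2-(bromomethyl)acrylate 12 of (S)-dienyl carbinol 10; C6 comes from catalytic asymmetric vinylation of Z-enal 7.
5. Enal 7 comes from prop-2-yn-1-ol by copper-catalysed anti-carbomagnesiation/iodination, silylation and formylation.

Assumption: atoms are labelled with germacrane numbering (C1–C15; C8 bears the ester, C15 is the hydroxymethyl carbon), and the target is read as 4S,5R,6S,7R,8R with a Z ring alkene and an E side-chain alkene.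

## Route

Step 1
Reactants: 1 prop-2-yn-1-ol; 2 but-3-en-1-ylmagnesium bromide
Product: 4 (2Z)-2-(but-3-en-1-yl)-3-iodoprop-2-en-1-ol, via alkenylmagnesium chelate 3 (not isolated)
Conditions: CuI (10 mol%), THF/Et2O, −20 °C → rt; then I2, −40 → 0 °C; aq. NH4Cl
Reagents that add atoms: iodine (II)
Why: Copper-catalysed anti-carbomagnesiation of a propargylic alkoxide (Duboudin–Jousseaume type) puts the butenyl group on the carbon next to CH2O and magnesium cis to the alkoxide in a five-membered chelate, so iodinolysis with retention gives the Z iodide with the future C6 position cis to C15 (no stereocenter).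

Step 2
Reactants: 4 (2Z)-2-(but-3-en-1-yl)-3-iodoprop-2-en-1-ol
Product: 5 tert-butyl{[(2Z)-2-(but-3-en-1-yl)-3-iodoprop-2-en-1-yl]oxy}dimethylsilane
Conditions: TBSCl, imidazole, CH2Cl2, 0 °C → rt
Reagents that add atoms: tert-butyldimethylsilyl chloride (CC(C)(C)[Si](C)(C)Cl)
Why: Standard silylation of a primary alcohol protects C15–OH for the organolithium, chromium and Mitsunobu steps and is removed together with the side-chain silyl ether at the end.

Step 3
Reactants: 5 tert-butyl{[(2Z)-2-(but-3-en-1-yl)-3-iodoprop-2-en-1-yl]oxy}dimethylsilane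
Product: 7 (2Z)-3-({[tert-butyl(dimethyl)silyl]oxy}methyl)hepta-2,6-dienal, via alkenyllithium 6 (not isolated)
Conditions: t-BuLi (2.1 equiv), Et2O, −78 °C, 20 min; DMF, −78 → 0 °C; aq. NH4Cl
Reagents that add atoms: N,N-dimethylformamide (CN(C)C=O)
Why: Iodine–lithium exchange proceeds with retention of alkene geometry and formylation with DMF gives the Z enal (C6 aldehyde cis to C15), while Et2O at −78 °C suppresses 1,4-silyl migration.

Step 4
Reactants: 7 (2Z)-3-({[tert-butyl(dimethyl)silyl]oxy}methyl)hepta-2,6-dienal; 8 ethenylmagnesium bromide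
Product: 10 (3S,4Z)-5-({[tert-butyl(dimethyl)silyl]oxy}methyl)nona-1,4,8-trien-3-ol, via divinylzinc 9 (not isolated)
Conditions: CH2=CHMgBr (4 equiv), ZnCl2 (2 equiv), THF, then 1,4-dioxane and filtration; (−)-MIB (10 mol%), toluene, −20 → 0 °C
Reagents that add atoms: none
Why: Amino-alcohol-catalysed enantioselective addition of an alkenylzinc to an aldehyde (Noyori–Oppolzer type) delivers the vinyl group to the Si face of the enal carbonyl, as (−)-MIB does for aryl and alkenyl aldehydes, setting C6 as S.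

Step 5
Reactants: 10 (3S,4Z)-5-({[tert-butyl(dimethyl)silyl]oxy}methyl)nona-1,4,8-trien-3-ol; 11 2-(bromomethyl)prop-2-enoic acid
Product: 12 (3S,4Z)-5-({[tert-butyl(dimethyl)silyl]oxy}methyl)nona-1,4,8-trien-3-yl 2-(bromomethyl)prop-2-enoate
Conditions: DCC, DMAP (5 mol%), CH2Cl2, −10 → 0 °C
Reagents that add atoms: none
Why: Steglich esterification acylates the secondary carbinol without touching its configuration, with low DMAP loading and low temperature keeping the allylic bromide intact.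

Step 6
Reactants: 12 (3S,4Z)-5-({[tert-butyl(dimethyl)silyl]oxy}methyl)nona-1,4,8-trien-3-yl 2-(bromomethyl)prop-2-enoate
Product: 13 (5R)-3-(bromomethyl)-5-[(1Z)-2-({[tert-butyl(dimethyl)silyl]oxy}methyl)hexa-1,5-dien-1-yl]furan-2(5H)-one
Conditions: second-generation Hoveyda–Grubbs catalyst (5 mol%), 1,4-benzoquinone (10 mol%), toluene (2 mM), 80 °C
Reagents that add atoms: none
Why: Ring-closing metathesis of an allylic acrylate to a butenolide is the only feasible closure, because the other terminal vinyl group sits trans to C6 across the C4=C5 bond and cannot close a seven-membered ring; the C6 stereocenter is untouched (the descriptor changes to R only through priorities).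

Step 7
Reactants: 14 3-methylbut-3-en-1-ol
Product: 15 3-methylbut-3-enal
Conditions: Dess–Martin periodinane, NaHCO3, CH2Cl2, 0 °C; cold filtered solution used at once
Reagents that add atoms: none
Why: Buffered Dess–Martin oxidation gives the β,γ-unsaturated aldehyde without acid- or base-promoted migration of the double bond into conjugation.

Step 8
Reactants: 13 (5R)-3-(bromomethyl)-5-[(1Z)-2-({[tert-butyl(dimethyl)silyl]oxy}methyl)hexa-1,5-dien-1-yl]furan-2(5H)-one; 15 3-methylbut-3-enal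
Product: 17 (4R,5R)-5-[(1Z)-2-({[tert-butyl(dimethyl)silyl]oxy}methyl)hexa-1,5-dien-1-yl]-4-[(1S)-1-hydroxy-3-methylbut-3-en-1-yl]-3-methylideneoxolan-2-one, via allylchromium dichloride 16 (not isolated)
Conditions: CrCl2 (4 equiv), THF, 0 °C → rt; 15 (2.5 equiv)
Reagents that add atoms: none
Why: In this Nozaki–Hiyama-type allylation, divalent chromium turns the allylic bromide into an allylchromium reagent in which the normally electrophilic butenolide β-carbon C7 is the nucleophile toward the aldehyde carbon C8, and a chair transition state on the ring face opposite the C6 dienyl group with the aldehyde chain equatorial gives the trans lactone (C7 R), the anti carbinol (C8 S) and the exocyclic methylene in one operation.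

Step 9
Reactants: 18 {[tert-butyl(dimethyl)silyl]oxy}acetaldehyde; 19 ethyl 2-(triphenylphosphoranylidene)propanoate
Product: 20 ethyl (2E)-4-{[tert-butyl(dimethyl)silyl]oxy}-2-methylbut-2-enoate
Conditions: CH2Cl2, rt
Reagents that add atoms: none
Why: Wittig olefination with a stabilised, α-branched ylide gives the E trisubstituted enoate with high selectivity.

Step 10
Reactants: 20 ethyl (2E)-4-{[tert-butyl(dimethyl)silyl]oxy}-2-methylbut-2-enoate
Product: 21 (2E)-4-{[tert-butyl(dimethyl)silyl]oxy}-2-methylbut-2-enoic acid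
Conditions: LiOH, THF/H2O, rt; then 1 M HCl to pH 4 at 0 °C
Reagents that add atoms: lithium hydroxide ([Li+].[OH-])
Why: Mild saponification cleaves the ethyl ester while the primary silyl ether and the alkene geometry are retained.

Step 11
Reactants: 17 (4R,5R)-5-[(1Z)-2-({[tert-butyl(dimethyl)silyl]oxy}methyl)hexa-1,5-dien-1-yl]-4-[(1S)-1-hydroxy-3-methylbut-3-en-1-yl]-3-methylideneoxolan-2-one; 21 (2E)-4-{[tert-butyl(dimethyl)silyl]oxy}-2-methylbut-2-enoic acid
Product: 22 (1R)-1-{(2R,3R)-2-[(1Z)-2-({[tert-butyl(dimethyl)silyl]oxy}methyl)hexa-1,5-dien-1-yl]-4-methylidene-5-oxooxolan-3-yl}-3-methylbut-3-en-1-yl (2E)-4-{[tert-butyl(dimethyl)silyl]oxy}-2-methylbut-2-enoate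
Conditions: PPh3, DIAD, toluene, 0 °C → rt (betaine pre-formed, then 21 and 17)
Reagents that add atoms: none
Why: Mitsunobu esterification displaces the activated C8 oxygen by the carboxylate in an SN2 step, so the 8S carbinol from the chair transition state is inverted to the required 8R ester while the side chain is installed.

Step 12
Reactants: 22 (1R)-1-{(2R,3R)-2-[(1Z)-2-({[tert-butyl(dimethyl)silyl]oxy}methyl)hexa-1,5-dien-1-yl]-4-methylidene-5-oxooxolan-3-yl}-3-methylbut-3-en-1-yl (2E)-4-{[tert-butyl(dimethyl)silyl]oxy}-2-methylbut-2-enoate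
Product: 23 (3aR,4R,6Z,10Z,11aR)-10-({[tert-butyl(dimethyl)silyl]oxy}methyl)-6-methyl-3-methylidene-2-oxo-2,3,3a,4,5,8,9,11a-octahydrocyclodeca[b]furan-4-yl (2E)-4-{[tert-butyl(dimethyl)silyl]oxy}-2-methylbut-2-enoate
Conditions: second-generation Grubbs catalyst (15 mol%, slow addition), 1,4-benzoquinone, toluene (0.5 mM), 80 °C
Reagents that add atoms: none
Why: Ring-closing metathesis between the C1 vinyl and the C10 isopropenyl groups is pre-organised by the trans lactone and the rigid C4=C5 bond, and the ten-membered ring accommodates the new trisubstituted alkene only as the Z isomer (C9 and C2 cis), with no stereocenter affected.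

Step 13
Reactants: 23 (3aR,4R,6Z,10Z,11aR)-10-({[tert-butyl(dimethyl)silyl]oxy}methyl)-6-methyl-3-methylidene-2-oxo-2,3,3a,4,5,8,9,11a-octahydrocyclodeca[b]furan-4-yl (2E)-4-{[tert-butyl(dimethyl)silyl]oxy}-2-methylbut-2-enoate
Product: 24 (3aR,4R,6Z,10Z,11aR)-10-(hydroxymethyl)-6-methyl-3-methylidene-2-oxo-2,3,3a,4,5,8,9,11a-octahydrocyclodeca[b]furan-4-yl (2E)-4-hydroxy-2-methylbut-2-enoate
Conditions: HF·pyridine, pyridine/THF, 0 °C → rt
Reagents that add atoms: none
Why: Buffered fluoride cleaves both primary silyl ethers in one operation without base, so the ester, the lactone and the Michael acceptor are untouched.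

Step 14
Reactants: 24 (3aR,4R,6Z,10Z,11aR)-10-(hydroxymethyl)-6-methyl-3-methylidene-2-oxo-2,3,3a,4,5,8,9,11a-octahydrocyclodeca[b]furan-4-yl (2E)-4-hydroxy-2-methylbut-2-enoate
Product: 25 target, (1(10)Z)-4α,5β-epoxy-15-hydroxy-8β-[(2E)-4-hydroxy-2-methylbut-2-enoyloxy]germacra-1(10),11(13)-dien-12,6α-olide (4S,5R,6S,7R,8R)
Conditions: Ti(OiPr)4 (20 mol%), L-(+)-DIPT (24 mol%), t-BuOOH (2 equiv), 4 Å MS, CH2Cl2, −20 °C
Reagents that add atoms: tert-butyl hydroperoxide (CC(C)(C)OO)
Why: Sharpless asymmetric epoxidation oxidises only the electron-rich C15 allylic alcohol (the side-chain hydroxy-enoate alkene is electron-poor and the other alkenes have no directing hydroxyl), and the L-(+)-tartrate catalyst, expected to be matched with attack on the exposed outer face of the C4=C5 bond, sets C4 as S and C5 as R.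

## Compound list

1 | prop-2-yn-1-ol | C#CCO | starting material
2 | but-3-en-1-ylmagnesium bromide | C=CCC[Mg]Br | starting material
3 | alkenylmagnesium chelate, 4-(but-3-en-1-yl)-2,5-dihydro-1,2-oxamagnesole | C=CCCC1=C[Mg]OC1 | intermediate
4 | (2Z)-2-(but-3-en-1-yl)-3-iodoprop-2-en-1-ol | C=CCC/C(CO)=C/I | intermediate
5 | tert-butyl{[(2Z)-2-(but-3-en-1-yl)-3-iodoprop-2-en-1-yl]oxy}dimethylsilane | C=CCC/C(CO[Si](C)(C)C(C)(C)C)=C/I | intermediate
6 | [(1Z)-2-({[tert-butyl(dimethyl)silyl]oxy}methyl)hexa-1,5-dien-1-yl]lithium | C=CCC/C(CO[Si](C)(C)C(C)(C)C)=C/[Li] | intermediate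
7 | (2Z)-3-({[tert-butyl(dimethyl)silyl]oxy}methyl)hepta-2,6-dienal | C=CCC/C(CO[Si](C)(C)C(C)(C)C)=C/C=O | intermediate
8 | ethenylmagnesium bromide | C=C[Mg]Br | starting material
9 | divinylzinc | C=C[Zn]C=C | intermediate
10 | (3S,4Z)-5-({[tert-butyl(dimethyl)silyl]oxy}methyl)nona-1,4,8-trien-3-ol | O[C@H](/C=C(/CCC=C)CO[Si](C)(C)C(C)(C)C)C=C | intermediate
11 | 2-(bromomethyl)prop-2-enoic acid | C=C(CBr)C(=O)O | starting material
12 | (3S,4Z)-5-({[tert-butyl(dimethyl)silyl]oxy}methyl)nona-1,4,8-trien-3-yl 2-(bromomethyl)prop-2-enoate | C=C(CBr)C(=O)O[C@H](/C=C(/CCC=C)CO[Si](C)(C)C(C)(C)C)C=C | intermediate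
13 | (5R)-3-(bromomethyl)-5-[(1Z)-2-({[tert-butyl(dimethyl)silyl]oxy}methyl)hexa-1,5-dien-1-yl]furan-2(5H)-one | O=C1O[C@H](/C=C(/CCC=C)CO[Si](C)(C)C(C)(C)C)C=C1CBr | intermediate
14 | 3-methylbut-3-en-1-ol | C=C(C)CCO | starting material
15 | 3-methylbut-3-enal | C=C(C)CC=O | intermediate
16 | ({(5R)-5-[(1Z)-2-({[tert-butyl(dimethyl)silyl]oxy}methyl)hexa-1,5-dien-1-yl]-2-oxo-2,5-dihydrofuran-3-yl}methyl)chromium dichloride (trivalent chromium) | O=C1O[C@H](/C=C(/CCC=C)CO[Si](C)(C)C(C)(C)C)C=C1C[Cr](Cl)Cl | intermediate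
17 | (4R,5R)-5-[(1Z)-2-({[tert-butyl(dimethyl)silyl]oxy}methyl)hexa-1,5-dien-1-yl]-4-[(1S)-1-hydroxy-3-methylbut-3-en-1-yl]-3-methylideneoxolan-2-one | C=C1C(=O)O[C@H](/C=C(/CCC=C)CO[Si](C)(C)C(C)(C)C)[C@H]1[C@@H](O)CC(C)=C | intermediate
18 | {[tert-butyl(dimethyl)silyl]oxy}acetaldehyde | O=CCO[Si](C)(C)C(C)(C)C | starting material
19 | ethyl 2-(triphenylphosphoranylidene)propanoate | CCOC(=O)C(C)=P(c1ccccc1)(c1ccccc1)c1ccccc1 | starting material
20 | ethyl (2E)-4-{[tert-butyl(dimethyl)silyl]oxy}-2-methylbut-2-enoate | CCOC(=O)/C(C)=C/CO[Si](C)(C)C(C)(C)C | intermediate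
21 | (2E)-4-{[tert-butyl(dimethyl)silyl]oxy}-2-methylbut-2-enoic acid | OC(=O)/C(C)=C/CO[Si](C)(C)C(C)(C)C | intermediate
22 | (1R)-1-{(2R,3R)-2-[(1Z)-2-({[tert-butyl(dimethyl)silyl]oxy}methyl)hexa-1,5-dien-1-yl]-4-methylidene-5-oxooxolan-3-yl}-3-methylbut-3-en-1-yl (2E)-4-{[tert-butyl(dimethyl)silyl]oxy}-2-methylbut-2-enoate | C=C1C(=O)O[C@H](/C=C(/CCC=C)CO[Si](C)(C)C(C)(C)C)[C@H]1[C@H](OC(=O)/C(C)=C/CO[Si](C)(C)C(C)(C)C)CC(C)=C | intermediate
23 | (3aR,4R,6Z,10Z,11aR)-10-({[tert-butyl(dimethyl)silyl]oxy}methyl)-6-methyl-3-methylidene-2-oxo-2,3,3a,4,5,8,9,11a-octahydrocyclodeca[b]furan-4-yl (2E)-4-{[tert-butyl(dimethyl)silyl]oxy}-2-methylbut-2-enoate | C=C1C(=O)O[C@@H]2/C=C(CO[Si](C)(C)C(C)(C)C)/CC/C=C(C)\C[C@@H](OC(=O)/C(C)=C/CO[Si](C)(C)C(C)(C)C)[C@@H]12 | intermediate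
24 | (3aR,4R,6Z,10Z,11aR)-10-(hydroxymethyl)-6-methyl-3-methylidene-2-oxo-2,3,3a,4,5,8,9,11a-octahydrocyclodeca[b]furan-4-yl (2E)-4-hydroxy-2-methylbut-2-enoate | C=C1C(=O)O[C@@H]2/C=C(CO)/CC/C=C(C)\C[C@@H](OC(=O)/C(C)=C/CO)[C@@H]12 | intermediate
25 | (1(10)Z)-4α,5β-epoxy-15-hydroxy-8β-[(2E)-4-hydroxy-2-methylbut-2-enoyloxy]germacra-1(10),11(13)-dien-12,6α-olide (4S,5R,6S,7R,8R) | C=C1C(=O)O[C@H]2[C@H]1[C@H](OC(=O)/C(C)=C/CO)C/C(C)=C\CC[C@@]1(CO)O[C@H]21 | target

## Step count and risks

Total steps: 14. Longest linear sequence: 11 (steps 1, 2, 3, 4, 5, 6, 8, 11, 12, 13, 14).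

**Step 12, macrocyclic ring-closing metathesis.** Closing a strained ten-membered ring onto a 1,1-disubstituted alkene may give oligomers or no reaction. The fallback sets out from 17 and comes back at 23. It changes the substrate and the order of events: the ring is closed before the acylation, on the free carbinol, whose small hydroxyl replaces the bulky silyloxy-enoate next to the isopropenyl partner. Metathesis of 17 at high dilution gives (3aR,4S,6Z,10Z,11aR)-10-({[tert-butyl(dimethyl)silyl]oxy}methyl)-4-hydroxy-6-methyl-3-methylidene-3a,4,5,8,9,11a-hexahydrocyclodeca[b]furan-2(3H)-one F6. Mitsunobu esterification of F6 with 21 (PPh3, DIAD) then inverts C8 on the ring and gives 23.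

**Step 11, Mitsunobu inversion.** The C8 carbinol is α-branched, and elimination toward C7 or participation of the lactone carbonyl can compete with the SN2 step. The fallback sets out from 17 and comes back at 22, replacing the SN2 inversion by a redox inversion and an acylation with retention. Buffered Dess–Martin oxidation of 17 gives (4S,5R)-5-[(1Z)-2-({[tert-butyl(dimethyl)silyl]oxy}methyl)hexa-1,5-dien-1-yl]-3-methylidene-4-(3-methylbut-3-enoyl)oxolan-2-one F4. Reagent-controlled reduction with (S)-Me-CBS oxazaborolidine and catecholborane at −78 °C gives (4R,5R)-5-[(1Z)-2-({[tert-butyl(dimethyl)silyl]oxy}methyl)hexa-1,5-dien-1-yl]-4-[(1R)-1-hydroxy-3-methylbut-3-en-1-yl]-3-methylideneoxolan-2-one F5. Yamaguchi esterification of F5 with 21 (2,4,6-trichlorobenzoyl chloride, Et3N, DMAP) gives 22. The ketone F4 must be kept away from base, which would move the exocyclic alkene into the ring.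

**Step 6, butenolide ring-closing metathesis.** A slow 2-substituted acrylate closure has to compete with dimerisation of the free terminal alkene, in the presence of an allylic bromide. The fallback sets out from 7 and comes back at 13 without any metathesis:
- Zinc-mediated asymmetric alkynylation of 7 with methyl propiolate (Me2Zn, ProPhenol ligand of the enantiomer that gives the 4R carbinol) gives methyl (4R,5Z)-6-({[tert-butyl(dimethyl)silyl]oxy}methyl)-4-hydroxydeca-5,9-dien-2-ynoate F1.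
- Semihydrogenation (H2, Pd on CaCO3 poisoned with Pb(OAc)2, quinoline) and spontaneous lactonisation of the Z enoate gives (5S)-5-[(1Z)-2-({[tert-butyl(dimethyl)silyl]oxy}methyl)hexa-1,5-dien-1-yl]furan-2(5H)-one F2.
- Phosphine-catalysed Morita–Baylis–Hillman hydroxymethylation (aqueous formaldehyde, PBu3) gives (5R)-3-(hydroxymethyl)-5-[(1Z)-2-({[tert-butyl(dimethyl)silyl]oxy}methyl)hexa-1,5-dien-1-yl]furan-2(5H)-one F3.
- Appel bromination of F3 (CBr4, PPh3) gives 13.

## Further compounds

F1 | step 6 | methyl (4R,5Z)-6-({[tert-butyl(dimethyl)silyl]oxy}methyl)-4-hydroxydeca-5,9-dien-2-ynoate | O[C@H](/C=C(/CCC=C)CO[Si](C)(C)C(C)(C)C)C#CC(=O)OC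
F2 | step 6 | (5S)-5-[(1Z)-2-({[tert-butyl(dimethyl)silyl]oxy}methyl)hexa-1,5-dien-1-yl]furan-2(5H)-one | O=C1O[C@H](/C=C(/CCC=C)CO[Si](C)(C)C(C)(C)C)C=C1
F3 | step 6 | (5R)-3-(hydroxymethyl)-5-[(1Z)-2-({[tert-butyl(dimethyl)silyl]oxy}methyl)hexa-1,5-dien-1-yl]furan-2(5H)-one | O=C1O[C@H](/C=C(/CCC=C)CO[Si](C)(C)C(C)(C)C)C=C1CO
F4 | step 11 | (4S,5R)-5-[(1Z)-2-({[tert-butyl(dimethyl)silyl]oxy}methyl)hexa-1,5-dien-1-yl]-3-methylidene-4-(3-methylbut-3-enoyl)oxolan-2-one | C=C1C(=O)O[C@H](/C=C(/CCC=C)CO[Si](C)(C)C(C)(C)C)[C@H]1C(=O)CC(C)=C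
F5 | step 11 | (4R,5R)-5-[(1Z)-2-({[tert-butyl(dimethyl)silyl]oxy}methyl)hexa-1,5-dien-1-yl]-4-[(1R)-1-hydroxy-3-methylbut-3-en-1-yl]-3-methylideneoxolan-2-one | C=C1C(=O)O[C@H](/C=C(/CCC=C)CO[Si](C)(C)C(C)(C)C)[C@H]1[C@H](O)CC(C)=C
F6 | step 12 | (3aR,4S,6Z,10Z,11aR)-10-({[tert-butyl(dimethyl)silyl]oxy}methyl)-4-hydroxy-6-methyl-3-methylidene-3a,4,5,8,9,11a-hexahydrocyclodeca[b]furan-2(3H)-one | C=C1C(=O)O[C@@H]2/C=C(CO[Si](C)(C)C(C)(C)C)/CC/C=C(C)\C[C@H](O)[C@@H]12
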